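**Retrosynthetic overview**

1. Ring labels: ring A is the 3‑aryloxy‑4,5‑dihydroxyphenyl ring, ring B the 1,4‑phenylene, ring C the 2‑aryloxy‑3,4‑dihydroxyphenyl ring, ring D the 1,2‑phenylene (ether O on C1, bridge CH2 on C2). The four OH groups travel as methyl ethers and are freed last.
2. Key disconnection: the C(sp2)–C(sp3) bond between ring D C2 and the adjacent CH2 of the ring A/ring D ethano bridge. It is made by hydroboration of a ring A vinyl group and intramolecular B‑alkyl Suzuki–Miyaura coupling with a ring D aryl chloride, which closes the 17‑membered ring with the bridge already saturated.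
3. Enabling feature: ring D carries nothing but the ether oxygen and, on the neighbouring carbon, that CH2, so it enters as a plain 2‑chlorophenyl group. Ring C is substituted on both carbons flanking its ether oxygen (C1 bridge, C3 OMe), so the arylpalladium species cannot divert to a dibenzofuran by C–H arylation.
4. The acyclic aryl chloride/styrene comes from Wittig methylenation, Ullmann etherification (ring A–O–ring B), iodonium O‑arylation (ring C–O–ring D) and a bibenzyl phenol made by Friedel–Crafts acylation/ortho‑demethylation of 1,2,3‑trimethoxybenzene and ionic hydrogenation.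
5. Order: rings A–D are bought as arenes; the only ring formed is the macrocycle (step 7), then global demethylation.

Key step: step 7

Assumption: the target has no stereocentre and is made as the neutral tetraphenol; all phenols are masked as methyl ethers until the final step.

**Step 1**
Reactants: 1 1,2,3‑trimethoxybenzene; 2 (4‑bromophenyl)acetyl chloride
Product: 4 2‑(4‑bromophenyl)‑1‑(2‑hydroxy‑3,4‑dimethoxyphenyl)ethan‑1‑one, via trimethoxy ketone 3 (not isolated)
Conditions: AlCl3 (2.5 equiv), CH2Cl2, 0 °C to rt; aq. HCl work‑up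
Reagents that add atoms: none
Why: Friedel–Crafts acylation should occur at C4 of 1 (para and ortho to methoxy groups), and the excess AlCl3, chelated between the new carbonyl and the neighbouring methoxy oxygen, should cleave only that ortho methyl ether (chelation‑controlled demethylation).

**Step 2**
Reactants: 4 2‑(4‑bromophenyl)‑1‑(2‑hydroxy‑3,4‑dimethoxyphenyl)ethan‑1‑one
Product: 5 6‑[2‑(4‑bromophenyl)ethyl]‑2,3‑dimethoxyphenol
Conditions: Et3SiH (3 equiv), CF3CO2H, rt to 50 °C
Reagents that add atoms: none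
Why: Ionic hydrogenation of the electron‑rich aryl ketone (protonation, hydride transfer from silicon, ionisation of the benzylic alcohol, second hydride transfer) should give the methylene, while the aryl bromide, phenol and methyl ethers are inert.

**Step 3**
Reactants: 6 1‑chloro‑2‑iodobenzene; 7 1,3,5‑trimethoxybenzene
Product: 9 (2‑chlorophenyl)(2,4,6‑trimethoxyphenyl)iodonium 4‑methylbenzenesulfonate, via hydroxy(tosyloxy)iodoarene 8 (not isolated)
Conditions: mCPBA (1.0 equiv), TsOH·H2O (1.0 equiv), MeCN, 77 °C; then 7, 77 °C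
Reagents that add atoms: 4‑methylbenzenesulfonic acid monohydrate, Cc1ccc(cc1)S(=O)(=O)O.O
Why: Peracid oxidation of the aryl iodide to the trivalent iodine hydroxy(tosyloxy) species, followed by electrophilic substitution on the very electron‑rich 1,3,5‑trimethoxybenzene, is the established one‑pot synthesis of aryl(trimethoxyphenyl)iodonium tosylates.

**Step 4**
Reactants: 5 6‑[2‑(4‑bromophenyl)ethyl]‑2,3‑dimethoxyphenol; 9 (2‑chlorophenyl)(2,4,6‑trimethoxyphenyl)iodonium 4‑methylbenzenesulfonate
Product: 10 1‑[2‑(4‑bromophenyl)ethyl]‑2‑(2‑chlorophenoxy)‑3,4‑dimethoxybenzene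
Conditions: t‑BuOK (1.1 equiv), THF, 0 °C; then 9, 40 °C
Reagents that add atoms: none
Why: Metal‑free O‑arylation of a phenoxide by a diaryliodonium salt (ligand coupling at trivalent iodine) tolerates two ortho substituents on the phenol, should transfer the 2‑chlorophenyl group because the electron‑rich trimethoxyphenyl ligand stays on iodine, and leaves the aryl bromide untouched.

**Step 5**
Reactants: 10 1‑[2‑(4‑bromophenyl)ethyl]‑2‑(2‑chlorophenoxy)‑3,4‑dimethoxybenzene; 11 3‑hydroxy‑4,5‑dimethoxybenzaldehyde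
Product: 12 3‑(4‑{2‑[2‑(2‑chlorophenoxy)‑3,4‑dimethoxyphenyl]ethyl}phenoxy)‑4,5‑dimethoxybenzaldehyde
Conditions: CuI (10 mol%), N,N‑dimethylglycine hydrochloride (30 mol%), Cs2CO3 (2 equiv), 1,4‑dioxane, 100 °C
Reagents that add atoms: none
Why: The copper‑catalysed Ullmann diaryl ether coupling should engage the unhindered ring B aryl bromide, whereas the hindered ring D aryl chloride is inert to copper under these conditions and the non‑enolisable aldehyde survives the carbonate base.

**Step 6**
Reactants: 12 3‑(4‑{2‑[2‑(2‑chlorophenoxy)‑3,4‑dimethoxyphenyl]ethyl}phenoxy)‑4,5‑dimethoxybenzaldehyde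
Product: 13 1‑(4‑{2‑[2‑(2‑chlorophenoxy)‑3,4‑dimethoxyphenyl]ethyl}phenoxy)‑5‑ethenyl‑2,3‑dimethoxybenzene
Conditions: Ph3PCH3Br (1.5 equiv), t‑BuOK (1.4 equiv), THF, 0 °C to rt
Reagents that add atoms: methyltriphenylphosphonium bromide, C[P+](c1ccccc1)(c1ccccc1)c1ccccc1.[Br-]
Why: Wittig methylenation of the only carbonyl group with the non‑stabilised ylide should give the ring A styrene without touching the aryl chloride or the ethers.

**Step 7**
Reactants: 13 1‑(4‑{2‑[2‑(2‑chlorophenoxy)‑3,4‑dimethoxyphenyl]ethyl}phenoxy)‑5‑ethenyl‑2,3‑dimethoxybenzene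
Product: 15 tetra‑O‑methyl ether of the target (17‑membered macrocycle; ring A 4,5‑dimethoxy, ring C 3,4‑dimethoxy), via B‑alkyl‑9‑BBN adduct 14 (not isolated)
Conditions: 9‑BBN‑H (1.5 equiv), THF, 0 °C to rt; then syringe‑pump addition (10 h) to Pd(OAc)2 (10 mol%), SPhos (20 mol%), K3PO4 (3 equiv), THF/H2O 10:1, 70 °C, final 2 mM
Reagents that add atoms: none
Why: 9‑BBN should add syn and anti‑Markovnikov to the ring A vinyl group, placing boron on the terminal carbon; zerovalent palladium (from Pd(OAc)2/SPhos) then inserts into the ring D C–Cl bond, the hydroxide‑activated borate transfers its primary alkyl group to divalent palladium, and reductive elimination forms the ring D C2–CH2 bond. The closest known reaction type is the macrocyclising intramolecular B‑alkyl Suzuki–Miyaura coupling, including its variant for aryl chlorides with dialkylbiarylphosphine ligands. The 17‑membered ring is closed end‑to‑end by reductive elimination from an 18‑membered palladacycle, and no stereocentre is formed. The step needs ring closure to beat oligomerisation and β‑hydride elimination: slow addition keeps 14 dilute, the ortho and meta diaryl ether bends should bring the chain ends together, and the bulky, electron‑rich SPhos ligand should make reductive elimination faster than β‑hydride loss. Regiochemistry at the bridge rests on the steric preference of 9‑BBN for the terminal carbon of a styrene. Diversion of the arylpalladium intermediate to a dibenzofuran is excluded because both ring C carbons ortho to the ether oxygen are substituted (bridge at C1, methoxy at C3).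

**Step 8**
Reactants: 15 tetra‑O‑methyl ether of the target
Product: 16 CNP0114693.0 (17‑membered macrocycle of rings A–D; OH on ring A C4 and C5 and on ring C C3 and C4)
Conditions: BBr3 (8 equiv), CH2Cl2, −78 °C to rt; then H2O, 0 °C (degassed work‑up)
Reagents that add atoms: none
Why: BBr3 cleavage of aryl methyl ethers (boron coordination to oxygen, bromide attack on the methyl group, hydrolysis of the aryl borates) should free all four phenols while diaryl ethers and the saturated bridges are inert.

**Compound list**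

1 | 1,2,3‑trimethoxybenzene | COc1cccc(OC)c1OC | starting material
2 | (4‑bromophenyl)acetyl chloride | O=C(Cl)Cc1ccc(Br)cc1 | starting material
3 | 2‑(4‑bromophenyl)‑1‑(2,3,4‑trimethoxyphenyl)ethan‑1‑one (not isolated) | COc1ccc(C(=O)Cc2ccc(Br)cc2)c(OC)c1OC | intermediate
4 | 2‑(4‑bromophenyl)‑1‑(2‑hydroxy‑3,4‑dimethoxyphenyl)ethan‑1‑one | COc1ccc(C(=O)Cc2ccc(Br)cc2)c(O)c1OC | intermediate
5 | 6‑[2‑(4‑bromophenyl)ethyl]‑2,3‑dimethoxyphenol | COc1ccc(CCc2ccc(Br)cc2)c(O)c1OC | intermediate
6 | 1‑chloro‑2‑iodobenzene | Clc1ccccc1I | starting material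
7 | 1,3,5‑trimethoxybenzene | COc1cc(OC)cc(OC)c1 | starting material
8 | (2‑chlorophenyl)(hydroxy)(tosyloxy)iodane (not isolated) | Cc1ccc(cc1)S(=O)(=O)OI(O)c1ccccc1Cl | intermediate
9 | (2‑chlorophenyl)(2,4,6‑trimethoxyphenyl)iodonium 4‑methylbenzenesulfonate | COc1cc(OC)c([I+]c2ccccc2Cl)c(OC)c1.Cc1ccc(cc1)S(=O)(=O)[O-] | intermediate
10 | 1‑[2‑(4‑bromophenyl)ethyl]‑2‑(2‑chlorophenoxy)‑3,4‑dimethoxybenzene | COc1ccc(CCc2ccc(Br)cc2)c(Oc2ccccc2Cl)c1OC | intermediate
11 | 3‑hydroxy‑4,5‑dimethoxybenzaldehyde | COc1cc(C=O)cc(O)c1OC | starting material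
12 | 3‑(4‑{2‑[2‑(2‑chlorophenoxy)‑3,4‑dimethoxyphenyl]ethyl}phenoxy)‑4,5‑dimethoxybenzaldehyde | COc1cc(C=O)cc(Oc2ccc(CCc3ccc(OC)c(OC)c3Oc3ccccc3Cl)cc2)c1OC | intermediate
13 | 1‑(4‑{2‑[2‑(2‑chlorophenoxy)‑3,4‑dimethoxyphenyl]ethyl}phenoxy)‑5‑ethenyl‑2,3‑dimethoxybenzene | C=Cc1cc(OC)c(OC)c(Oc2ccc(CCc3ccc(OC)c(OC)c3Oc3ccccc3Cl)cc2)c1 | intermediate
14 | 9‑{2‑[3‑(4‑{2‑[2‑(2‑chlorophenoxy)‑3,4‑dimethoxyphenyl]ethyl}phenoxy)‑4,5‑dimethoxyphenyl]ethyl}‑9‑borabicyclo[3.3.1]nonane (not isolated) | COc1cc(CCB2C3CCCC2CCC3)cc(Oc2ccc(CCc3ccc(OC)c(OC)c3Oc3ccccc3Cl)cc2)c1OC | intermediate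
15 | tetra‑O‑methyl ether of the target (17‑membered macrocycle; ring A 4,5‑dimethoxy, ring C 3,4‑dimethoxy) | COc1cc2cc(c1OC)Oc1ccc(cc1)CCc1ccc(OC)c(OC)c1Oc1ccccc1CC2 | intermediate
16 | CNP0114693.0 | Oc1cc2cc(c1O)Oc1ccc(cc1)CCc1ccc(O)c(O)c1Oc1ccccc1CC2 | target

**Totals**

Total step count: 8. Longest linear sequence: 7 steps (steps 1, 2, 4, 5, 6, 7, 8); step 3 prepares the arylating reagent on a side branch.

**Steps most likely to fail**

1. Step 7. Ring closure may lose to intermolecular coupling (oligomerisation), and the alkylpalladium intermediate may undergo β‑hydride elimination or the borane may protodeboronate before transmetalation. Fallback: setting out from 13, an intramolecular Mizoroki–Heck reaction (Pd2(dba)3, P(t‑Bu)3·HBF4, Cy2NMe, 1,4‑dioxane, 100 °C, 2 mM) should form the same ring D C2–carbon bond at the alkene oxidation level and give the macrocyclic (E)‑stilbene tetramethyl ether F1. Hydrogenation of its C=C bond (H2, Pd/C, EtOAc, rt) comes back to the route at 15.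

2. Step 4. Aryl transfer to the doubly ortho‑substituted phenoxide may be slow, and base‑induced aryne formation from the iodonium salt could scramble the position of chlorine. Fallback: setting out from 5, SNAr with 1‑fluoro‑2‑nitrobenzene (K2CO3, DMF, 80 °C) should give the nitro diaryl ether 1‑[2‑(4‑bromophenyl)ethyl]‑3,4‑dimethoxy‑2‑(2‑nitrophenoxy)benzene F2. Reduction (Fe powder, NH4Cl, EtOH/H2O, 80 °C) gives the aniline 2‑{6‑[2‑(4‑bromophenyl)ethyl]‑2,3‑dimethoxyphenoxy}aniline F3, and Sandmeyer chlorination (t‑BuONO, CuCl2, MeCN, 60 °C) comes back to the route at 10.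

3. Step 5. The copper‑catalysed etherification may stall with the moderately nucleophilic aldehyde‑bearing phenol, or protodebromination may compete. Fallback: setting out from 10, Miyaura borylation of the aryl bromide (B2pin2, Pd(dppf)Cl2, KOAc, 1,4‑dioxane, 80 °C; the hindered aryl chloride should not react) reverses the polarity and gives the pinacol boronate 2‑(4‑{2‑[2‑(2‑chlorophenoxy)‑3,4‑dimethoxyphenyl]ethyl}phenyl)‑4,4,5,5‑tetramethyl‑1,3,2‑dioxaborolane F4. Chan–Lam etherification with 11 (Cu(OAc)2, pyridine, B(OH)3, 4 Å molecular sieves, MeCN, air, 60 °C) comes back to the route at 12.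

**Further compounds**

F1 | step 7 | macrocyclic (E)‑stilbene tetramethyl ether (ring D–CH=CH–ring A in place of the ethano bridge of 15) | COc1cc2cc(c1OC)Oc1ccc(cc1)CCc1ccc(OC)c(OC)c1Oc1ccccc1/C=C/2
F2 | step 4 | 1‑[2‑(4‑bromophenyl)ethyl]‑3,4‑dimethoxy‑2‑(2‑nitrophenoxy)benzene | COc1ccc(CCc2ccc(Br)cc2)c(Oc2ccccc2[N+](=O)[O-])c1OC
F3 | step 4 | 2‑{6‑[2‑(4‑bromophenyl)ethyl]‑2,3‑dimethoxyphenoxy}aniline | COc1ccc(CCc2ccc(Br)cc2)c(Oc2ccccc2N)c1OC
F4 | step 5 | 2‑(4‑{2‑[2‑(2‑chlorophenoxy)‑3,4‑dimethoxyphenyl]ethyl}phenyl)‑4,4,5,5‑tetramethyl‑1,3,2‑dioxaborolane | COc1ccc(CCc2ccc(cc2)B2OC(C)(C)C(C)(C)O2)c(Oc2ccccc2Cl)c1OC
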